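**Plan**

- Retrosynthesis: the enoate side chain is cut at C12–C13 (B-alkyl Suzuki–Miyaura coupling) and at C11=C12 (Wittig methylenation of a C11 aldehyde). The C6 carbinol with its C7=C8 alkene is traced back through a 7-en-6-one to a C6 silyl enol ether.
- Enabling feature: ring B (C5, C6, C7, C8, C9, C10) is then a cyclohexene with oxygen on C6 and the alkene at C6=C7. It is the adduct of a 2-siloxydiene C5=C6–C7=C8 and an E enal C9=C10 whose formyl carbon C11 and methyl C20 are cis. Cutting C5–C10 and C8–C9 opens rings A and B together.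
- The acyclic trienal is cut at C6–C7 (propenyl addition), at C5–C6 (one-carbon homologation) and at C4–C18 (1,2-shift in an epoxy silyl ether). This leads to a symmetric diene-diol made from hepta-1,6-diyne.
- Forward order: the chain is built linearly (steps 1–11), both rings close in one step (step 12), ring B is adjusted (steps 13–17), and the side chain is completed and C18 unmasked (steps 19–20).
- Stereochemistry: C4 comes from a Sharpless epoxidation followed by a stereospecific anti 1,2-shift. C5, C9 and C10 come from the endo transition state of the E enal, and their sense relative to C4 from the chair-like tether. C6 comes from hydride addition followed by Mitsunobu inversion. The 13E alkene comes from an E enol triflate.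

Key step: step 12

Remark: atoms carry labdane numbers (C1–C10 decalin, C11–C16 side chain, C17 methyl on C8, C18 oxygenated carbon and C19 methyl on C4, C20 methyl on C10); hydride is assumed to reach the C6 carbonyl of the 7-en-6-one from the face opposite the axial C19 and C20 methyl groups, which is why one inversion at C6 is planned.

**Route**

Step 1
Reactants: 1 hepta-1,6-diyne
Product: 4 (2E,7E)-3,7-dimethylnona-2,7-diene-1,9-diol, via bis(alkenyl)alane 2 (not isolated), via dilithium bis(alkenyl)alanate 3 (not isolated)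
Conditions: Me3Al, Cp2ZrCl2 (cat.), CH2Cl2, rt; n-BuLi, THF, −78 °C; (CH2O)n, −78 °C → rt; aq. work-up
Reagents that add atoms: trimethylaluminium C[Al](C)C; paraformaldehyde (formaldehyde) C=O
Why: Zirconocene-catalysed syn methylalumination (Negishi carboalumination) puts CH3 on the internal and aluminium on the terminal carbon of each alkyne, and the derived alkenylalanate is hydroxymethylated with retention, so both trisubstituted alkenes should form E.

Step 2
Reactants: 4 (2E,7E)-3,7-dimethylnona-2,7-diene-1,9-diol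
Product: 5 (2E,7E)-9-hydroxy-3,7-dimethylnona-2,7-dien-1-yl pivalate
Conditions: NaH (1 equiv), THF, 0 °C; PivCl (1 equiv), 0 °C → rt
Reagents that add atoms: pivaloyl chloride CC(C)(C)C(Cl)=O
Why: Acylation of the monosodium alkoxide of the symmetric diol (statistical mono-esterification) should give mainly the mono-pivalate with diol and di-ester recyclable, and the pivalate has no α-hydrogen and survives every step up to its reductive removal in step 10.

Step 3
Reactants: 5 (2E,7E)-9-hydroxy-3,7-dimethylnona-2,7-dien-1-yl pivalate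
Product: 6 (2E)-6-[(2R,3R)-3-(hydroxymethyl)-2-methyloxiran-2-yl]-3-methylhex-2-en-1-yl pivalate
Conditions: Ti(OiPr)4 (cat.), D-(−)-diethyl tartrate (cat.), t-BuOOH, 4 Å MS, CH2Cl2, −20 °C
Reagents that add atoms: tert-butyl hydroperoxide CC(C)(C)OO
Why: Sharpless asymmetric epoxidation acts only on the alkene that carries the free allylic hydroxyl, and D-(−)-tartrate delivers oxygen to the face that gives the (2R,3R)-epoxide, which is the source of the C4 configuration.

Step 4
Reactants: 6 (2E)-6-[(2R,3R)-3-(hydroxymethyl)-2-methyloxiran-2-yl]-3-methylhex-2-en-1-yl pivalate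
Product: 7 (2E)-6-[(2R,3R)-3-{[(tert-butyldiphenylsilyl)oxy]methyl}-2-methyloxiran-2-yl]-3-methylhex-2-en-1-yl pivalate
Conditions: TBDPSCl, imidazole, DMF, rt
Reagents that add atoms: tert-butyl(chloro)diphenylsilane CC(C)(C)[Si](Cl)(c1ccccc1)c1ccccc1
Why: Imidazole-mediated silylation of the primary hydroxyl gives the epoxy silyl ether needed for the rearrangement and installs the bulky group that C18 keeps until the last step.

Step 5
Reactants: 7 (2E)-6-[(2R,3R)-3-{[(tert-butyldiphenylsilyl)oxy]methyl}-2-methyloxiran-2-yl]-3-methylhex-2-en-1-yl pivalate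
Product: 8 (2E,7R)-7-{[(tert-butyldiphenylsilyl)oxy]methyl}-3,7-dimethyl-8-oxooct-2-en-1-yl pivalate
Conditions: MABR [methylaluminium bis(4-bromo-2,6-di-tert-butylphenoxide), 20 mol%], CH2Cl2, −78 → −20 °C
Reagents that add atoms: none
Why: In this organoaluminium-promoted epoxy silyl ether rearrangement (a semipinacol-type 1,2-shift) the bulky Lewis acid opens the epoxide at its tertiary carbon and the siloxymethyl group migrates anti to the leaving oxygen, so the epoxide chirality is transferred with inversion into the quaternary C4 of a β-siloxy aldehyde that has no α-hydrogen and cannot epimerise.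

Step 6
Reactants: 8 (2E,7R)-7-{[(tert-butyldiphenylsilyl)oxy]methyl}-3,7-dimethyl-8-oxooct-2-en-1-yl pivalate
Product: 10 (2E,7S)-7-{[(tert-butyldiphenylsilyl)oxy]methyl}-3,7-dimethyl-9-oxonon-2-en-1-yl pivalate, via methyl enol ether 9 (not isolated)
Conditions: Ph3P(CH2OMe)Cl, KHMDS, THF, 0 °C → rt; then 2 M HCl, THF, rt
Reagents that add atoms: (methoxymethyl)triphenylphosphonium chloride [Cl-].COC[P+](c1ccccc1)(c1ccccc1)c1ccccc1; water O
Why: Wittig methoxymethylenation of the non-enolisable neopentyl aldehyde followed by acid hydrolysis of the enol ether is the standard one-carbon homologation and gives the C6 aldehyde with C5 as a methylene, the TBDPS ether and the allylic pivalate being stable to brief aqueous acid.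

Step 7
Reactants: 10 (2E,7S)-7-{[(tert-butyldiphenylsilyl)oxy]methyl}-3,7-dimethyl-9-oxonon-2-en-1-yl pivalate; 11 (E)-1-bromoprop-1-ene
Product: 13 (2E,7S,10E)-7-{[(tert-butyldiphenylsilyl)oxy]methyl}-9-hydroxy-3,7-dimethyldodeca-2,10-dien-1-yl pivalate (both C9 epimers), via (E)-prop-1-enyllithium 12 (not isolated)
Conditions: 11, t-BuLi (2 equiv), Et2O, −78 °C; then 10, −78 °C; aq. NH4Cl
Reagents that add atoms: none
Why: Bromine–lithium exchange proceeds with retention of the E geometry and the alkenyllithium adds to the aldehyde at −78 °C much faster than to the hindered pivalate (1,2-addition of an organolithium), the new carbinol centre being formed unselectively and removed in step 8.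

Step 8
Reactants: 13 (2E,7S,10E)-7-{[(tert-butyldiphenylsilyl)oxy]methyl}-9-hydroxy-3,7-dimethyldodeca-2,10-dien-1-yl pivalate
Product: 14 (2E,7S,10E)-7-{[(tert-butyldiphenylsilyl)oxy]methyl}-3,7-dimethyl-9-oxododeca-2,10-dien-1-yl pivalate
Conditions: Dess–Martin periodinane, CH2Cl2, rt
Reagents that add atoms: none
Why: Dess–Martin oxidation of the secondary allylic alcohol gives the E propenyl ketone without touching the other alkene or the protecting groups.

Step 9
Reactants: 14 (2E,7S,10E)-7-{[(tert-butyldiphenylsilyl)oxy]methyl}-3,7-dimethyl-9-oxododeca-2,10-dien-1-yl pivalate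
Product: 15 (2E,7S,8Z,10E)-9-[(tert-butyldimethylsilyl)oxy]-7-{[(tert-butyldiphenylsilyl)oxy]methyl}-3,7-dimethyldodeca-2,8,10-trien-1-yl pivalate
Conditions: TBSOTf, Et3N, CH2Cl2, −78 → 0 °C
Reagents that add atoms: tert-butyldimethylsilyl trifluoromethanesulfonate CC(C)(C)[Si](C)(C)OS(=O)(=O)C(F)(F)F
Why: Soft enolisation with silyl triflate and amine removes an α′ proton of the enone to give the cross-conjugated 2-siloxydiene, and the Z enol ether (oxygen cis to C4) should result because the quaternary C4 avoids the propenyl group, which also puts the tether in the outside position needed for cyclisation.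

Step 10
Reactants: 15 (2E,7S,8Z,10E)-9-[(tert-butyldimethylsilyl)oxy]-7-{[(tert-butyldiphenylsilyl)oxy]methyl}-3,7-dimethyldodeca-2,8,10-trien-1-yl pivalate
Product: 16 (2E,7S,8Z,10E)-9-[(tert-butyldimethylsilyl)oxy]-7-{[(tert-butyldiphenylsilyl)oxy]methyl}-3,7-dimethyldodeca-2,8,10-trien-1-ol
Conditions: DIBAL-H, CH2Cl2, −78 °C; Rochelle salt work-up
Reagents that add atoms: none
Why: DIBAL-H cleaves the pivalate reductively at −78 °C under non-acidic conditions that the silyl dienol ether and the silyl ether tolerate.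

Step 11
Reactants: 16 (2E,7S,8Z,10E)-9-[(tert-butyldimethylsilyl)oxy]-7-{[(tert-butyldiphenylsilyl)oxy]methyl}-3,7-dimethyldodeca-2,8,10-trien-1-ol
Product: 17 (2E,7S,8Z,10E)-9-[(tert-butyldimethylsilyl)oxy]-7-{[(tert-butyldiphenylsilyl)oxy]methyl}-3,7-dimethyldodeca-2,8,10-trienal
Conditions: MnO2, CH2Cl2, rt
Reagents that add atoms: none
Why: Manganese dioxide oxidises the primary allylic alcohol to the E enal under neutral conditions (allylic oxidation) and leaves the acid-sensitive siloxydiene intact.

Step 12
Reactants: 17 (2E,7S,8Z,10E)-9-[(tert-butyldimethylsilyl)oxy]-7-{[(tert-butyldiphenylsilyl)oxy]methyl}-3,7-dimethyldodeca-2,8,10-trienal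
Product: 18 (4S,5S,8R,9R,10R)-6-[(tert-butyldimethylsilyl)oxy]-18-[(tert-butyldiphenylsilyl)oxy]-12,13,14,15,16-pentanorlabd-6-en-11-al
Conditions: Me2AlCl (0.3 equiv), CH2Cl2 (dilute), −78 → −30 °C
Reagents that add atoms: none
Why: The Lewis acid binds the formyl group of 17 and lowers the LUMO of the E enal, which adds across the tethered 2-siloxydiene in a concerted but asynchronous [4+2] in which the bond from the nucleophilic diene terminus C5 to the enal β-carbon C10 runs ahead of the C8–C9 bond; the closest known reaction type is the Lewis-acid-promoted intramolecular Diels–Alder reaction of 1,7,9-decatrienals that carry 2-siloxydienes. Ring B closes as the new cyclohexene through C5–C10 and C8–C9 with the silyl enol ether left at C6=C7, and ring A closes as a six-membered ring because the four carbons C1–C4 link C10 to C5 in a chair-like tether. The trans ring fusion at C5 and C10 comes from the endo transition state, in which the aluminium-bound formyl group and with it the C20 methyl lie under the diene while the tether points away; the E enal fixes C11 on C9 cis to C20, and the E propenyl terminus puts C17 on C8 cis to C11, a centre that is removed in step 14. The sense of the new centres relative to C4 is set by the chair tether, which should keep the CH2OTBDPS group equatorial and leave the smaller methyl syn-axial to C20; this preference is expected to be moderate, and the isomer formed on the other diene face would be removed by chromatography. The step therefore needs endo and facial selectivity, the first secured by the Lewis acid and the E geometry of both partners, the second by the size difference at C4 helped by the bulky silyl group and the low temperature. The β,β-disubstituted dienophile carbon is acceptable because the reaction is intramolecular and polarity-matched, the siloxy group on C6 ending para to the formyl-bearing C9.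

Step 13
Reactants: 18 (4S,5S,8R,9R,10R)-6-[(tert-butyldimethylsilyl)oxy]-18-[(tert-butyldiphenylsilyl)oxy]-12,13,14,15,16-pentanorlabd-6-en-11-al
Product: 19 (4S,5S,8S,9R,10S)-6-[(tert-butyldimethylsilyl)oxy]-18-[(tert-butyldiphenylsilyl)oxy]-13,14,15,16-tetranorlabda-6,11-diene
Conditions: Ph3PCH3Br, KHMDS, THF, −78 → 0 °C
Reagents that add atoms: methyltriphenylphosphonium bromide [Br-].C[P+](c1ccccc1)(c1ccccc1)c1ccccc1
Why: Wittig methylenation turns the hindered aldehyde into the C11=C12 vinyl group before the C7=C8 alkene exists, so that the aldehyde cannot move into conjugation, and the base-stable silyl enol ether keeps the C6 ketone masked.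

Step 14
Reactants: 19 (4S,5S,8S,9R,10S)-6-[(tert-butyldimethylsilyl)oxy]-18-[(tert-butyldiphenylsilyl)oxy]-13,14,15,16-tetranorlabda-6,11-diene
Product: 20 (4S,5S,9R,10S)-18-[(tert-butyldiphenylsilyl)oxy]-13,14,15,16-tetranorlabda-7,11-dien-6-one
Conditions: Pd(OAc)2 (1.1 equiv), MeCN, rt
Reagents that add atoms: none
Why: In the Saegusa–Ito oxidation the palladium enolate formed from the silyl enol ether is carbon-bound at C7 and can only undergo syn β-hydride elimination towards C8, because the carbons flanking C5 are quaternary, which gives the 7-en-6-one and erases the C8 centre.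

Step 15
Reactants: 20 (4S,5S,9R,10S)-18-[(tert-butyldiphenylsilyl)oxy]-13,14,15,16-tetranorlabda-7,11-dien-6-one
Product: 21 (4S,5S,6S,9R,10S)-18-[(tert-butyldiphenylsilyl)oxy]-13,14,15,16-tetranorlabda-7,11-dien-6-ol
Conditions: NaBH4, CeCl3·7H2O, MeOH, −20 °C
Reagents that add atoms: none
Why: Luche reduction gives 1,2-addition only, and hydride should approach C6 from the face opposite the axial C19 and C20 methyl groups, so the new hydroxyl is expected cis to C20 (6S).

Step 16
Reactants: 21 (4S,5S,6S,9R,10S)-18-[(tert-butyldiphenylsilyl)oxy]-13,14,15,16-tetranorlabda-7,11-dien-6-ol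
Product: 22 (4S,5S,6R,9R,10S)-18-[(tert-butyldiphenylsilyl)oxy]-13,14,15,16-tetranorlabda-7,11-dien-6-yl 4-nitrobenzoate
Conditions: 4-O2NC6H4CO2H, PPh3, DIAD, toluene, 0 °C → rt
Reagents that add atoms: 4-nitrobenzoic acid OC(=O)c1ccc(cc1)[N+](=O)[O-]
Why: In the Mitsunobu reaction the activated allylic oxygen is displaced by 4-nitrobenzoate with inversion, and since the face of C6 syn to C19 and C20 is blocked the carboxylate can only enter trans to C20, which gives the required 6R configuration.

Step 17
Reactants: 22 (4S,5S,6R,9R,10S)-18-[(tert-butyldiphenylsilyl)oxy]-13,14,15,16-tetranorlabda-7,11-dien-6-yl 4-nitrobenzoate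
Product: 23 (4S,5S,6R,9R,10S)-18-[(tert-butyldiphenylsilyl)oxy]-13,14,15,16-tetranorlabda-7,11-dien-6-ol
Conditions: K2CO3 (cat.), MeOH, rt
Reagents that add atoms: none
Why: Carbonate-catalysed transesterification with methanol removes the electron-poor benzoate and leaves the silyl ether and both alkenes untouched.

Step 18
Reactants: 24 methyl acetoacetate
Product: 25 methyl (E)-3-{[(trifluoromethyl)sulfonyl]oxy}but-2-enoate
Conditions: Tf2O, aq. Me4NOH, hexane/toluene, 5 °C
Reagents that add atoms: trifluoromethanesulfonic anhydride O=S(=O)(OS(=O)(=O)C(F)(F)F)C(F)(F)F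
Why: O-Triflation of the acetoacetate enolate with a non-chelating tetraalkylammonium counter-ion should give the E enol triflate (triflate trans to the ester), which fixes the later 13E geometry.

Step 19
Reactants: 23 (4S,5S,6R,9R,10S)-18-[(tert-butyldiphenylsilyl)oxy]-13,14,15,16-tetranorlabda-7,11-dien-6-ol; 25 methyl (E)-3-{[(trifluoromethyl)sulfonyl]oxy}but-2-enoate
Product: 27 methyl (4S,5S,6R,9R,10S,13E)-18-[(tert-butyldiphenylsilyl)oxy]-6-hydroxylabda-7,13-dien-15-oate, via B-alkyl-9-BBN borane 26 (not isolated)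
Conditions: 9-BBN (2.5 equiv), THF, rt; then 3 M aq. K3PO4, 25, PdCl2(dppf) (5 mol%), AsPh3, DMF, rt
Reagents that add atoms: none
Why: 9-BBN hydroborates only the monosubstituted C11=C12 alkene with boron at C12 (the free hydroxyl merely consumes extra borane), and the B-alkyl Suzuki–Miyaura coupling with the enol triflate forms C12–C13 with retention of the alkene geometry.

Step 20
Reactants: 27 methyl (4S,5S,6R,9R,10S,13E)-18-[(tert-butyldiphenylsilyl)oxy]-6-hydroxylabda-7,13-dien-15-oate
Product: 28 methyl (4S,5S,6R,9R,10S,13E)-6,18-dihydroxylabda-7,13-dien-15-oate (CNP0149445.1)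
Conditions: TBAF, AcOH, THF, rt
Reagents that add atoms: none
Why: Fluoride cleaves the silicon–oxygen bond of the primary TBDPS ether (desilylation), buffered with acetic acid so that the methyl ester and the allylic alcohol are not affected.

**Compound list**

1 | hepta-1,6-diyne | C#CCCCC#C | starting material
2 | [(1E,6E)-2,6-dimethylhepta-1,6-diene-1,7-diyl]bis(dimethylalane) | C[Al](C)/C=C(\C)CCC/C(C)=C/[Al](C)C | intermediate
3 | dilithium bis(butyl)alanate of 2 | [Li+].[Li+].CCCC[Al-](C)(C)/C=C(\C)CCC/C(C)=C/[Al-](C)(C)CCCC | intermediate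
4 | (2E,7E)-3,7-dimethylnona-2,7-diene-1,9-diol | OC/C=C(\C)CCC/C(C)=C/CO | intermediate
5 | (2E,7E)-9-hydroxy-3,7-dimethylnona-2,7-dien-1-yl pivalate | CC(C)(C)C(=O)OC/C=C(\C)CCC/C(C)=C/CO | intermediate
6 | (2E)-6-[(2R,3R)-3-(hydroxymethyl)-2-methyloxiran-2-yl]-3-methylhex-2-en-1-yl pivalate | OC[C@H]1O[C@]1(C)CCC/C(C)=C/COC(=O)C(C)(C)C | intermediate
7 | (2E)-6-[(2R,3R)-3-{[(tert-butyldiphenylsilyl)oxy]methyl}-2-methyloxiran-2-yl]-3-methylhex-2-en-1-yl pivalate | CC(C)(C)[Si](OC[C@H]1O[C@]1(C)CCC/C(C)=C/COC(=O)C(C)(C)C)(c1ccccc1)c1ccccc1 | intermediate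
8 | (2E,7R)-7-{[(tert-butyldiphenylsilyl)oxy]methyl}-3,7-dimethyl-8-oxooct-2-en-1-yl pivalate | O=C[C@@](C)(CO[Si](c1ccccc1)(c1ccccc1)C(C)(C)C)CCC/C(C)=C/COC(=O)C(C)(C)C | intermediate
9 | (2E,7S)-7-{[(tert-butyldiphenylsilyl)oxy]methyl}-9-methoxy-3,7-dimethylnona-2,8-dien-1-yl pivalate (8E/8Z mixture) | COC=C[C@@](C)(CO[Si](c1ccccc1)(c1ccccc1)C(C)(C)C)CCC/C(C)=C/COC(=O)C(C)(C)C | intermediate
10 | (2E,7S)-7-{[(tert-butyldiphenylsilyl)oxy]methyl}-3,7-dimethyl-9-oxonon-2-en-1-yl pivalate | O=CC[C@@](C)(CO[Si](c1ccccc1)(c1ccccc1)C(C)(C)C)CCC/C(C)=C/COC(=O)C(C)(C)C | intermediate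
11 | (E)-1-bromoprop-1-ene | C/C=C/Br | starting material
12 | (E)-prop-1-enyllithium | C/C=C/[Li] | intermediate
13 | (2E,7S,10E)-7-{[(tert-butyldiphenylsilyl)oxy]methyl}-9-hydroxy-3,7-dimethyldodeca-2,10-dien-1-yl pivalate (both C9 epimers) | C/C=C/C(O)C[C@@](C)(CO[Si](c1ccccc1)(c1ccccc1)C(C)(C)C)CCC/C(C)=C/COC(=O)C(C)(C)C | intermediate
14 | (2E,7S,10E)-7-{[(tert-butyldiphenylsilyl)oxy]methyl}-3,7-dimethyl-9-oxododeca-2,10-dien-1-yl pivalate | C/C=C/C(=O)C[C@@](C)(CO[Si](c1ccccc1)(c1ccccc1)C(C)(C)C)CCC/C(C)=C/COC(=O)C(C)(C)C | intermediate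
15 | (2E,7S,8Z,10E)-9-[(tert-butyldimethylsilyl)oxy]-7-{[(tert-butyldiphenylsilyl)oxy]methyl}-3,7-dimethyldodeca-2,8,10-trien-1-yl pivalate | C/C=C/C(O[Si](C)(C)C(C)(C)C)=C/[C@@](C)(CO[Si](c1ccccc1)(c1ccccc1)C(C)(C)C)CCC/C(C)=C/COC(=O)C(C)(C)C | intermediate
16 | (2E,7S,8Z,10E)-9-[(tert-butyldimethylsilyl)oxy]-7-{[(tert-butyldiphenylsilyl)oxy]methyl}-3,7-dimethyldodeca-2,8,10-trien-1-ol | C/C=C/C(O[Si](C)(C)C(C)(C)C)=C/[C@@](C)(CO[Si](c1ccccc1)(c1ccccc1)C(C)(C)C)CCC/C(C)=C/CO | intermediate
17 | (2E,7S,8Z,10E)-9-[(tert-butyldimethylsilyl)oxy]-7-{[(tert-butyldiphenylsilyl)oxy]methyl}-3,7-dimethyldodeca-2,8,10-trienal | C/C=C/C(O[Si](C)(C)C(C)(C)C)=C/[C@@](C)(CO[Si](c1ccccc1)(c1ccccc1)C(C)(C)C)CCC/C(C)=C/C=O | intermediate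
18 | (4S,5S,8R,9R,10R)-6-[(tert-butyldimethylsilyl)oxy]-18-[(tert-butyldiphenylsilyl)oxy]-12,13,14,15,16-pentanorlabd-6-en-11-al (trans-decalin; CHO, C17, C19 and C20 on one face; H-5, H-8, H-9 and CH2OTBDPS on the other) | O=C[C@@H]1[C@H](C)C=C(O[Si](C)(C)C(C)(C)C)[C@@H]2[C@@](C)(CO[Si](c3ccccc3)(c3ccccc3)C(C)(C)C)CCC[C@@]12C | intermediate
19 | (4S,5S,8S,9R,10S)-6-[(tert-butyldimethylsilyl)oxy]-18-[(tert-butyldiphenylsilyl)oxy]-13,14,15,16-tetranorlabda-6,11-diene | C=C[C@@H]1[C@H](C)C=C(O[Si](C)(C)C(C)(C)C)[C@@H]2[C@@](C)(CO[Si](c3ccccc3)(c3ccccc3)C(C)(C)C)CCC[C@@]12C | intermediate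
20 | (4S,5S,9R,10S)-18-[(tert-butyldiphenylsilyl)oxy]-13,14,15,16-tetranorlabda-7,11-dien-6-one | C=C[C@@H]1C(C)=CC(=O)[C@@H]2[C@@](C)(CO[Si](c3ccccc3)(c3ccccc3)C(C)(C)C)CCC[C@@]12C | intermediate
21 | (4S,5S,6S,9R,10S)-18-[(tert-butyldiphenylsilyl)oxy]-13,14,15,16-tetranorlabda-7,11-dien-6-ol (6-OH cis to C20) | C=C[C@@H]1C(C)=C[C@H](O)[C@@H]2[C@@](C)(CO[Si](c3ccccc3)(c3ccccc3)C(C)(C)C)CCC[C@@]12C | intermediate
22 | (4S,5S,6R,9R,10S)-18-[(tert-butyldiphenylsilyl)oxy]-13,14,15,16-tetranorlabda-7,11-dien-6-yl 4-nitrobenzoate (6-O trans to C20) | C=C[C@@H]1C(C)=C[C@@H](OC(=O)c3ccc(cc3)[N+](=O)[O-])[C@@H]2[C@@](C)(CO[Si](c3ccccc3)(c3ccccc3)C(C)(C)C)CCC[C@@]12C | intermediate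
23 | (4S,5S,6R,9R,10S)-18-[(tert-butyldiphenylsilyl)oxy]-13,14,15,16-tetranorlabda-7,11-dien-6-ol (6-OH trans to C20) | C=C[C@@H]1C(C)=C[C@@H](O)[C@@H]2[C@@](C)(CO[Si](c3ccccc3)(c3ccccc3)C(C)(C)C)CCC[C@@]12C | intermediate
24 | methyl acetoacetate | COC(=O)CC(C)=O | starting material
25 | methyl (E)-3-{[(trifluoromethyl)sulfonyl]oxy}but-2-enoate | COC(=O)/C=C(\C)OS(=O)(=O)C(F)(F)F | intermediate
26 | 9-[(4S,5S,6R,9R,10S)-18-[(tert-butyldiphenylsilyl)oxy]-6-hydroxy-13,14,15,16-tetranorlabd-7-en-12-yl]-9-borabicyclo[3.3.1]nonane | B1(CC[C@@H]2C(C)=C[C@@H](O)[C@@H]3[C@@](C)(CO[Si](c4ccccc4)(c4ccccc4)C(C)(C)C)CCC[C@@]23C)C2CCCC1CCC2 | intermediate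
27 | methyl (4S,5S,6R,9R,10S,13E)-18-[(tert-butyldiphenylsilyl)oxy]-6-hydroxylabda-7,13-dien-15-oate | COC(=O)/C=C(\C)CC[C@@H]1C(C)=C[C@@H](O)[C@@H]2[C@@](C)(CO[Si](c3ccccc3)(c3ccccc3)C(C)(C)C)CCC[C@@]12C | intermediate
28 | methyl (4S,5S,6R,9R,10S,13E)-6,18-dihydroxylabda-7,13-dien-15-oate = methyl (2E)-5-[(1R,4R,4aS,5S,8aS)-4-hydroxy-5-(hydroxymethyl)-2,5,8a-trimethyl-1,4,4a,5,6,7,8,8a-octahydronaphthalen-1-yl]-3-methylpent-2-enoate | COC(=O)/C=C(\C)CC[C@@H]1C(C)=C[C@@H](O)[C@@H]2[C@@](C)(CO)CCC[C@@]12C | target

**Step count and risks**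

Total step count: 20 (19 in the main line and one for coupling partner 25). Longest linear sequence: 19 steps (steps 1–17, 19 and 20).

The three steps most likely to fail, in order of risk:

Step 12. The chair-like tether may discriminate only weakly between the methyl and the CH2OTBDPS group on C4, so that the enal adds to both faces of the diene. The trisubstituted enal may also react slowly enough for the siloxydiene to be lost by protodesilylation. The fallback moves the choice of face from the substrate to the reagent. Trienal 17 would be cyclised with a chiral oxazaborolidinium triflimide, a known class of Lewis acid for cycloadditions of enals with 2-silyloxydienes. The catalyst antipode would be chosen so that the enal face it leaves open is the one that gives the required relation to C4. This path runs from 17 to 18 and makes no new compound (F0).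

Step 16. The alkoxyphosphonium ion may form slowly at the hindered pseudoaxial hydroxyl, and the activated oxygen may be lost by elimination to the 5,7-diene or by ionisation with capture at C8. The fallback sets out from 19 and brings the C6 oxygen in from the open face by epoxidation, without any displacement at C6.
- The silyl enol ether of 19 is cleaved with MeLi and the lithium enolate is trapped with PhNTf2 to give the C6 enol triflate F1.
- Palladium-catalysed reduction with tributylammonium formate gives the 6,11-diene F2.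
- mCPBA should epoxidise the ring alkene from the face opposite C19 and C20 and leave the vinyl group, giving the 6,7-epoxide F3.
- Diethylaluminium 2,2,6,6-tetramethylpiperidide then removes H-8, which is syn to the epoxide oxygen and far more accessible than H-5, and opens the C7–O bond.

This gives the allylic alcohol with the C6 oxygen trans to C20, where the path returns to the route at 23.

Step 1. The second methylalumination may stall, or a terminal alkyne may be metalated instead, which would give mixtures of mono- and bis-adducts. The fallback sets out from 1 and uses hydroxyl-directed hydroalumination in place of carbometalation.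
- Double deprotonation with n-BuLi and hydroxymethylation with paraformaldehyde gives nona-2,7-diyne-1,9-diol F4.
- Red-Al trans-hydroalumination directed by each hydroxyl, followed by iodine, gives (2Z,7Z)-3,7-diiodonona-2,7-diene-1,9-diol F5.
- Lithium dimethylcuprate replaces each iodine by methyl with retention.

The path returns to the route at 4.

**Further compounds**

F0 | step 12 | none | none
F1 | step 16 | (4S,5S,8S,9R,10S)-18-[(tert-butyldiphenylsilyl)oxy]-13,14,15,16-tetranorlabda-6,11-dien-6-yl trifluoromethanesulfonate | C=C[C@@H]1[C@H](C)C=C(OS(=O)(=O)C(F)(F)F)[C@@H]2[C@@](C)(CO[Si](c3ccccc3)(c3ccccc3)C(C)(C)C)CCC[C@@]12C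
F2 | step 16 | 18-[(tert-butyldiphenylsilyl)oxy]-13,14,15,16-tetranorlabda-6,11-diene (ring stereochemistry as in 19) | C=C[C@@H]1[C@H](C)C=C[C@@H]2[C@@](C)(CO[Si](c3ccccc3)(c3ccccc3)C(C)(C)C)CCC[C@@]12C
F3 | step 16 | 6,7-epoxide of F2 with the oxygen trans to C20 | C=C[C@@H]1[C@H](C)[C@H]3O[C@H]3[C@@H]2[C@@](C)(CO[Si](c4ccccc4)(c4ccccc4)C(C)(C)C)CCC[C@@]12C
F4 | step 1 | nona-2,7-diyne-1,9-diol | OCC#CCCCC#CCO
F5 | step 1 | (2Z,7Z)-3,7-diiodonona-2,7-diene-1,9-diol | OC/C=C(\I)CCC/C(I)=C/CO
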